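**Retrosynthetic overview**

1. The strategy rests on Ce, the unfunctionalised CH2 that joins C7 of ring B (C1–C8–C7–C6–C5–C9) to Cd of the cyclopentane (C3–Ca–Cb–Cc–Cd). Ce is taken as the radical left by decarboxylation of a C7-endo acetic acid, so the last step forms Ce–Cd (seven-membered cage ring) and Cc–Cb (cyclopentane) and releases isopropenyl by loss of PhSO2• from a 3-methyl-4-(phenylsulfonyl)but-2-enyl arm on C3.
2. C3 is made quaternary just before that: Knoevenagel condensation with isobutyraldehyde (isobutenyl, ends endo), then Pd-catalysed allylation on the exo face with ClCH2CH=C(CH3)CH2SO2Ph (from isoprene and PhSO2Cl).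
3. Ce must sit endo on C7, but malonyl annulation of ring B is expected to give the 7-exo epimer; C7 is therefore re-set on the bicycle: side-chain alcohol → enal (C7=Ce) → iminium transfer hydrogenation from the exo face.
4. Ring A (C1–C2–C3–C4–C5–C9) comes from Effenberger annulation of a silyl enol ether with malonyl dichloride; benzoyl enters at C1 by bridgehead lithiation of the vinylogous ester.
5. Ring B comes from 4-silyloxybutanal and methyl vinyl ketone (organocatalytic Michael addition sets C7, which relays chirality to C1 and C5 before it is inverted), aldol condensation, C5 geranylation and two methyl cuprate additions for C8. Ring order: B, then A, then cage ring and cyclopentane together.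

Key step: step 22

Numbering: C1 (bridgehead, benzoyl), C2, C3, C4, C5 (bridgehead, geranyl), C6, C7, C8 (CMe2), C9 (bridging C=O); endo = towards the other six-membered ring, exo = away from it; geranyl = (2E)-3,7-dimethylocta-2,6-dien-1-yl; TBDPS = tert-butyldiphenylsilyl.

Assumption: bridgehead deprotonation is taken to occur at C1 when C2 is the carbonyl carbon of the vinylogous ester, so the 4-methoxy isomer is carried on; compounds 8–11 and 13 are mixtures at the enolisable C5 (and at C8 in 9), centres that are erased later.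

**Route**

Step 1
Reactants: 1 butane-1,4-diol
Product: 2 4-[(tert-butyldiphenylsilyl)oxy]butan-1-ol
Conditions: TBDPSCl (0.33 equiv), imidazole, DMF, 0 °C → rt (diol in excess)
Reagents that add atoms: tert-butyl(chloro)diphenylsilane, CC(C)(C)[Si](Cl)(c1ccccc1)c1ccccc1
Why: Statistical monosilylation of a symmetrical diol used in excess is a routine O-silylation; TBDPS is chosen to survive the acid chloride and HCl of step 9 and the amide bases used later.

Step 2
Reactants: 2 4-[(tert-butyldiphenylsilyl)oxy]butan-1-ol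
Product: 3 4-[(tert-butyldiphenylsilyl)oxy]butanal
Conditions: TEMPO (cat.), PhI(OAc)2, CH2Cl2, rt
Reagents that add atoms: none
Why: TEMPO/hypervalent iodine oxidation of a primary alcohol should stop cleanly at the aldehyde.

Step 3
Reactants: 3 4-[(tert-butyldiphenylsilyl)oxy]butanal; 4 methyl vinyl ketone
Product: 5 (R)-2-{2-[(tert-butyldiphenylsilyl)oxy]ethyl}-5-oxohexanal
Conditions: (R)-α,α-diphenylprolinol trimethylsilyl ether (10 mol %), ethyl 3,4-dihydroxybenzoate (20 mol %), neat, 4 °C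
Reagents that add atoms: none
Why: Enamine-catalysed Michael addition of an aldehyde to an enone, in which the enamine is attacked on the face remote from the diaryl(silyloxy)methyl group, so the (R)-catalyst should give the (R)-aldehyde whose stereocentre becomes C7.

Step 4
Reactants: 5 (R)-2-{2-[(tert-butyldiphenylsilyl)oxy]ethyl}-5-oxohexanal
Product: 6 (R)-4-{2-[(tert-butyldiphenylsilyl)oxy]ethyl}cyclohex-2-en-1-one
Conditions: LiOH, i-PrOH, rt
Reagents that add atoms: none
Why: Intramolecular aldol condensation of the methyl ketone onto the aldehyde closes ring B under mild base, so that cyclisation should consume the epimerisable aldehyde faster than it racemises.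

Step 5
Reactants: 6 (R)-4-{2-[(tert-butyldiphenylsilyl)oxy]ethyl}cyclohex-2-en-1-one; 7 geranyl bromide
Product: 8 (4R)-4-{2-[(tert-butyldiphenylsilyl)oxy]ethyl}-6-geranylcyclohex-2-en-1-one (C6 epimers)
Conditions: LDA, THF, −78 °C; then 7, DMPU, −78 → −30 °C
Reagents that add atoms: none
Why: Kinetic α′-deprotonation of the enone and SN2 alkylation with the allylic bromide place geranyl on the future C5 without touching the γ-hydrogen at the stereocentre; the new centre is enolisable and is erased in step 9.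

Step 6
Reactants: 8 (4R)-4-{2-[(tert-butyldiphenylsilyl)oxy]ethyl}-6-geranylcyclohex-2-en-1-one
Product: 9 {[(4R)-4-{2-[(tert-butyldiphenylsilyl)oxy]ethyl}-6-geranyl-3-methylcyclohex-1-en-1-yl]oxy}trimethylsilane (epimers at C3 and C6)
Conditions: Me2CuLi, TMSCl, THF, −78 °C; Et3N quench
Reagents that add atoms: lithium dimethylcuprate, [Li+].C[Cu-]C; chlorotrimethylsilane, C[Si](C)(C)Cl
Why: TMSCl-accelerated cuprate conjugate addition with in situ O-silylation gives the regiodefined silyl enol ether needed for the Saegusa–Ito oxidation.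

Step 7
Reactants: 9 {[(4R)-4-{2-[(tert-butyldiphenylsilyl)oxy]ethyl}-6-geranyl-3-methylcyclohex-1-en-1-yl]oxy}trimethylsilane
Product: 10 (4R)-4-{2-[(tert-butyldiphenylsilyl)oxy]ethyl}-6-geranyl-3-methylcyclohex-2-en-1-one (C6 epimers)
Conditions: Pd(OAc)2 (10 mol %), O2 (1 atm), DMSO, rt
Reagents that add atoms: none
Why: Saegusa–Ito oxidation re-forms the enone, now β-methylated, through an oxo-π-allylpalladium species and β-hydride elimination, and leaves the isolated trisubstituted alkenes alone.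

Step 8
Reactants: 10 (4R)-4-{2-[(tert-butyldiphenylsilyl)oxy]ethyl}-6-geranyl-3-methylcyclohex-2-en-1-one
Product: 11 {[(4R)-4-{2-[(tert-butyldiphenylsilyl)oxy]ethyl}-6-geranyl-3,3-dimethylcyclohex-1-en-1-yl]oxy}trimethylsilane (C6 epimers)
Conditions: Me2CuLi, TMSCl, THF, −78 → −40 °C; Et3N quench
Reagents that add atoms: lithium dimethylcuprate, [Li+].C[Cu-]C; chlorotrimethylsilane, C[Si](C)(C)Cl
Why: A second TMSCl-assisted cuprate addition builds the quaternary gem-dimethyl carbon (future C8) and delivers the silyl enol ether for the annulation.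

Step 9
Reactants: 11 {[(4R)-4-{2-[(tert-butyldiphenylsilyl)oxy]ethyl}-6-geranyl-3,3-dimethylcyclohex-1-en-1-yl]oxy}trimethylsilane; 12 malonyl dichloride
Product: 14 (1S,5R,7R)-7-exo-{2-[(tert-butyldiphenylsilyl)oxy]ethyl}-5-geranyl-8,8-dimethylbicyclo[3.3.1]nonane-2,4,9-trione (enolised across C2/C4), via keto acid chloride 13 (not isolated)
Conditions: Et2O, −20 °C → rt; then aq KOH, BnEt3NCl
Reagents that add atoms: none
Why: Effenberger cyclization, in which C-acylation of the silyl enol ether and a second C-acylation at the other α-carbon by the pendant acid chloride close ring A as a 1,3-diaxial bridge on the face of ring B anti to the C7 side chain, so the (R)-centre fixes C1 and C5 in the sense of the target and leaves the side chain exo.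

Step 10
Reactants: 14 (1S,5R,7R)-7-exo-{2-[(tert-butyldiphenylsilyl)oxy]ethyl}-5-geranyl-8,8-dimethylbicyclo[3.3.1]nonane-2,4,9-trione
Product: 15 7-exo-{2-[(tert-butyldiphenylsilyl)oxy]ethyl}-5-geranyl-4-methoxy-8,8-dimethylbicyclo[3.3.1]non-3-ene-2,9-dione
Conditions: TMSCHN2, MeOH/toluene, 0 °C → rt; chromatographic separation from the 2-methoxy isomer
Reagents that add atoms: (trimethylsilyl)diazomethane, C[Si](C)(C)C=[N+]=[N-]
Why: O-methylation of the enolised β-diketone gives the vinylogous ester needed for bridgehead metalation; both regioisomers are expected and the 4-methoxy isomer is the one used.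

Step 11
Reactants: 15 7-exo-{2-[(tert-butyldiphenylsilyl)oxy]ethyl}-5-geranyl-4-methoxy-8,8-dimethylbicyclo[3.3.1]non-3-ene-2,9-dione; 16 benzoyl chloride
Product: 17 1-benzoyl-7-exo-{2-[(tert-butyldiphenylsilyl)oxy]ethyl}-5-geranyl-4-methoxy-8,8-dimethylbicyclo[3.3.1]non-3-ene-2,9-dione
Conditions: LDA (2 equiv), THF, −78 °C; then 16, −78 → −40 °C
Reagents that add atoms: none
Why: Bridgehead lithiation of the vinylogous ester at C1, which is flanked by the C2 and C9 carbonyl groups, followed by C-acylation installs the benzoyl group with the configuration imposed by the bicycle.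

Step 12
Reactants: 17 1-benzoyl-7-exo-{2-[(tert-butyldiphenylsilyl)oxy]ethyl}-5-geranyl-4-methoxy-8,8-dimethylbicyclo[3.3.1]non-3-ene-2,9-dione
Product: 18 1-benzoyl-5-geranyl-7-exo-(2-hydroxyethyl)-4-methoxy-8,8-dimethylbicyclo[3.3.1]non-3-ene-2,9-dione
Conditions: HF·pyridine, THF, 0 °C → rt
Reagents that add atoms: none
Why: Acidic fluoride removes the silyl ether without exposing the triacylmethane carbon C1 to basic fluoride.

Step 13
Reactants: 18 1-benzoyl-5-geranyl-7-exo-(2-hydroxyethyl)-4-methoxy-8,8-dimethylbicyclo[3.3.1]non-3-ene-2,9-dione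
Product: 20 (E)-2-[1-benzoyl-5-geranyl-4-methoxy-8,8-dimethyl-2,9-dioxobicyclo[3.3.1]non-3-en-7-ylidene]acetaldehyde, via exo aldehyde 19 (not isolated)
Conditions: IBX (3 equiv), DMSO, 75 °C
Reagents that add atoms: none
Why: IBX oxidises the alcohol to the aldehyde and then dehydrogenates it to the conjugated enal, which erases the C7 stereocentre once it has done its relay work; the formyl group should point away from the C8 methyl groups and no further dehydrogenation is possible because C5 and C1 are quaternary.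

Step 14
Reactants: 20 (E)-2-[1-benzoyl-5-geranyl-4-methoxy-8,8-dimethyl-2,9-dioxobicyclo[3.3.1]non-3-en-7-ylidene]acetaldehyde
Product: 21 1-benzoyl-5-geranyl-4-methoxy-8,8-dimethyl-7-endo-(2-oxoethyl)bicyclo[3.3.1]non-3-ene-2,9-dione
Conditions: Hantzsch ester (1.3 equiv), Bn2NH·CF3CO2H (20 mol %), THF, rt
Reagents that add atoms: none
Why: Iminium-catalysed transfer hydrogenation is specific for the enal among all alkenes present, and hydride should reach C7 from the exo (equatorial) face of the chair ring B because the endo face is closed by the transannular C3 and the axial C1–C2 and C5–C4 bonds, which places CH2CHO endo.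

Step 15
Reactants: 21 1-benzoyl-5-geranyl-4-methoxy-8,8-dimethyl-7-endo-(2-oxoethyl)bicyclo[3.3.1]non-3-ene-2,9-dione
Product: 22 1-benzoyl-7-endo-(2,2-dimethoxyethyl)-5-geranyl-4-methoxy-8,8-dimethylbicyclo[3.3.1]non-3-ene-2,9-dione
Conditions: HC(OMe)3, MeOH, PPTS (cat.), rt
Reagents that add atoms: trimethyl orthoformate, COC(OC)OC; methanol, CO
Why: Acetalisation masks the endo aldehyde, which would otherwise undergo aldol addition with C3 once the trione is set free.

Step 16
Reactants: 22 1-benzoyl-7-endo-(2,2-dimethoxyethyl)-5-geranyl-4-methoxy-8,8-dimethylbicyclo[3.3.1]non-3-ene-2,9-dione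
Product: 23 1-benzoyl-7-endo-(2,2-dimethoxyethyl)-5-geranyl-8,8-dimethylbicyclo[3.3.1]nonane-2,4,9-trione (enolised across C2/C4)
Conditions: LiCl (10 equiv), DMSO, 120 °C; dilute acid work-up
Reagents that add atoms: none
Why: SN2 O-demethylation of the vinylogous ester by chloride frees the trione under non-basic conditions that spare the C1 triacylmethane and the acetal.

Step 17
Reactants: 23 1-benzoyl-7-endo-(2,2-dimethoxyethyl)-5-geranyl-8,8-dimethylbicyclo[3.3.1]nonane-2,4,9-trione; 24 isobutyraldehyde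
Product: 26 1-benzoyl-7-endo-(2,2-dimethoxyethyl)-5-geranyl-4-hydroxy-8,8-dimethyl-3-(2-methylprop-1-en-1-yl)bicyclo[3.3.1]non-3-ene-2,9-dione, via alkylidene trione 25 (not isolated)
Conditions: 24 (3 equiv), piperidine/AcOH (cat.), CH2Cl2, 4 Å MS, rt
Reagents that add atoms: none
Why: Knoevenagel condensation at C3 gives the alkylidene trione, whose γ-hydrogen allows tautomerisation to the enolised 3-alkenyl trione, while a second Michael addition is disfavoured by the two quaternary bridgeheads that flank the dione.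

Step 18
Reactants: 27 isoprene; 28 benzenesulfonyl chloride
Product: 29 {[(2E)-4-chloro-2-methylbut-2-en-1-yl]sulfonyl}benzene
Conditions: CuCl (cat.), Et3N·HCl (cat.), MeCN, 100 °C, sealed tube
Reagents that add atoms: none
Why: Copper-catalysed addition of a sulfonyl chloride to a 1,3-diene, in which the sulfonyl radical adds to the CH2 next to the methyl-bearing carbon to give the more substituted allyl radical and chlorine is transferred to the far terminus (1,4-adduct, E favoured).

Step 19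
Reactants: 26 1-benzoyl-7-endo-(2,2-dimethoxyethyl)-5-geranyl-4-hydroxy-8,8-dimethyl-3-(2-methylprop-1-en-1-yl)bicyclo[3.3.1]non-3-ene-2,9-dione; 29 {[(2E)-4-chloro-2-methylbut-2-en-1-yl]sulfonyl}benzene
Product: 30 1-benzoyl-7-endo-(2,2-dimethoxyethyl)-5-geranyl-8,8-dimethyl-3-endo-(2-methylprop-1-en-1-yl)-3-exo-[(2E)-3-methyl-4-(phenylsulfonyl)but-2-en-1-yl]bicyclo[3.3.1]nonane-2,4,9-trione
Conditions: Pd(PPh3)4 (5 mol %), Et3N, THF, rt
Reagents that add atoms: none
Why: Tsuji–Trost allylation in which the soft dienolate attacks the unsubstituted π-allyl terminus through C3 (O-allyl product re-ionises) and from the exo face, the endo face being screened by the C8 methyl and C6 hydrogen of the boat-shaped ring B, so the isobutenyl group is pushed endo.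

Step 20
Reactants: 30 1-benzoyl-7-endo-(2,2-dimethoxyethyl)-5-geranyl-8,8-dimethyl-3-endo-(2-methylprop-1-en-1-yl)-3-exo-[(2E)-3-methyl-4-(phenylsulfonyl)but-2-en-1-yl]bicyclo[3.3.1]nonane-2,4,9-trione
Product: 31 1-benzoyl-5-geranyl-8,8-dimethyl-3-endo-(2-methylprop-1-en-1-yl)-3-exo-[(2E)-3-methyl-4-(phenylsulfonyl)but-2-en-1-yl]-7-endo-(2-oxoethyl)bicyclo[3.3.1]nonane-2,4,9-trione
Conditions: PPTS, acetone/H2O, 40 °C
Reagents that add atoms: water, O
Why: Mild acid hydrolysis of the dimethyl acetal should leave the trisubstituted alkenes and the non-enolisable tetraketone untouched.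

Step 21
Reactants: 31 1-benzoyl-5-geranyl-8,8-dimethyl-3-endo-(2-methylprop-1-en-1-yl)-3-exo-[(2E)-3-methyl-4-(phenylsulfonyl)but-2-en-1-yl]-7-endo-(2-oxoethyl)bicyclo[3.3.1]nonane-2,4,9-trione
Product: 32 2-{1-benzoyl-5-geranyl-8,8-dimethyl-3-endo-(2-methylprop-1-en-1-yl)-3-exo-[(2E)-3-methyl-4-(phenylsulfonyl)but-2-en-1-yl]-2,4,9-trioxobicyclo[3.3.1]nonan-7-endo-yl}acetic acid
Conditions: NaClO2, NaH2PO4, 2-methylbut-2-ene (excess), t-BuOH/H2O, 0 °C → rt
Reagents that add atoms: sodium chlorite, [Na+].[O-]Cl=O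
Why: Pinnick oxidation converts the aldehyde to the acid at pH about 4 while the alkene scavenger protects the geranyl and isobutenyl double bonds from hypochlorous acid.

Step 22
Reactants: 32 2-{1-benzoyl-5-geranyl-8,8-dimethyl-3-endo-(2-methylprop-1-en-1-yl)-3-exo-[(2E)-3-methyl-4-(phenylsulfonyl)but-2-en-1-yl]-2,4,9-trioxobicyclo[3.3.1]nonan-7-endo-yl}acetic acid
Product: 36 target CNP0110731.1, via primary radical 33 (not isolated), via tertiary radical 34 (not isolated), via sulfonylalkyl radical 35 (not isolated)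
Conditions: Pt anode / Pt cathode, undivided cell, constant current (ca. 100 mA cm−2, 1.5–2 F mol−1), Et3N (0.1 equiv), MeOH–MeCN 1:1, 0.02 M, 0–10 °C
Reagents that add atoms: none
Why: Proposed new method: one-electron oxidation of the carboxylate at platinum and loss of CO2 should give the endo C7–CH2• radical 33 (Ce), which adds to Cd, the CH terminus of the endo isobutenyl group, after which the tertiary Cc radical 34 adds to Cb of the exo allyl sulfone arm and radical 35 expels PhSO2• by β-scission to leave the isopropenyl group. The closest known reactions are Kolbe electrolysis with tandem radical cyclisation of unsaturated acids and radical addition–fragmentation of allyl sulfones, neither of which has been run as a transannular sequence on a bicyclo[3.3.1]nonane. The cage ring C3–C4–C5–C6–C7–Ce–Cd (equally C3–C2–C1–C8–C7–Ce–Cd) closes 7-exo-trig across the C3/C7 gap and the cyclopentane C3–Ca–Cb–Cc–Cd closes 5-exo-trig. Cd is set by the isobutenyl rotamer that keeps CMe2 on the C4/C6 side away from the equatorial C8 methyl group, so that Cd–H faces C2/C8, and Cb is set by a chair-like 5-exo transition state that puts the forming isopropenyl carbon trans to Ce on the cyclopentane. The step needs the 7-exo addition to outrun radical dimerisation and further oxidation to the cation; this is served by the endo/endo placement of Ce and the isobutenyl group on the rigid bicycle, by the Markovnikov sense of both additions, by the fact that the endo radical cannot reach the equatorial geranyl group, and by the irreversible sulfonyl β-scission that ends the sequence without a radical–radical step.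

**Compound list**

1 | butane-1,4-diol | OCCCCO | starting material
2 | 4-[(tert-butyldiphenylsilyl)oxy]butan-1-ol | CC(C)(C)[Si](c1ccccc1)(c1ccccc1)OCCCCO | intermediate
3 | 4-[(tert-butyldiphenylsilyl)oxy]butanal | CC(C)(C)[Si](c1ccccc1)(c1ccccc1)OCCCC=O | intermediate
4 | methyl vinyl ketone | CC(=O)C=C | starting material
5 | (R)-2-{2-[(tert-butyldiphenylsilyl)oxy]ethyl}-5-oxohexanal | CC(C)(C)[Si](c1ccccc1)(c1ccccc1)OCC[C@H](C=O)CCC(C)=O | intermediate
6 | (R)-4-{2-[(tert-butyldiphenylsilyl)oxy]ethyl}cyclohex-2-en-1-one | CC(C)(C)[Si](c1ccccc1)(c1ccccc1)OCC[C@H]1CCC(=O)C=C1 | intermediate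
7 | geranyl bromide | BrC/C=C(\C)CCC=C(C)C | starting material
8 | (4R)-4-{2-[(tert-butyldiphenylsilyl)oxy]ethyl}-6-geranylcyclohex-2-en-1-one (C6 epimers) | CC(C)(C)[Si](c1ccccc1)(c1ccccc1)OCC[C@H]1CC(C/C=C(\C)CCC=C(C)C)C(=O)C=C1 | intermediate
9 | {[(4R)-4-{2-[(tert-butyldiphenylsilyl)oxy]ethyl}-6-geranyl-3-methylcyclohex-1-en-1-yl]oxy}trimethylsilane (epimers at C3 and C6) | CC(C)(C)[Si](c1ccccc1)(c1ccccc1)OCC[C@H]1CC(C/C=C(\C)CCC=C(C)C)C(O[Si](C)(C)C)=CC1C | intermediate
10 | (4R)-4-{2-[(tert-butyldiphenylsilyl)oxy]ethyl}-6-geranyl-3-methylcyclohex-2-en-1-one (C6 epimers) | CC(C)(C)[Si](c1ccccc1)(c1ccccc1)OCC[C@H]1CC(C/C=C(\C)CCC=C(C)C)C(=O)C=C1C | intermediate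
11 | {[(4R)-4-{2-[(tert-butyldiphenylsilyl)oxy]ethyl}-6-geranyl-3,3-dimethylcyclohex-1-en-1-yl]oxy}trimethylsilane (C6 epimers) | CC(C)(C)[Si](c1ccccc1)(c1ccccc1)OCC[C@H]1CC(C/C=C(\C)CCC=C(C)C)C(O[Si](C)(C)C)=CC1(C)C | intermediate
12 | malonyl dichloride | O=C(Cl)CC(Cl)=O | starting material
13 | 3-[(5R)-5-{2-[(tert-butyldiphenylsilyl)oxy]ethyl}-3-geranyl-6,6-dimethyl-2-oxocyclohexyl]-3-oxopropanoyl chloride (not isolated) | CC(C)(C)[Si](c1ccccc1)(c1ccccc1)OCC[C@H]1CC(C/C=C(\C)CCC=C(C)C)C(=O)C(C(=O)CC(Cl)=O)C1(C)C | intermediate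
14 | (1S,5R,7R)-7-exo-{2-[(tert-butyldiphenylsilyl)oxy]ethyl}-5-geranyl-8,8-dimethylbicyclo[3.3.1]nonane-2,4,9-trione | CC(C)(C)[Si](c1ccccc1)(c1ccccc1)OCC[C@H]1C[C@]2(C/C=C(\C)CCC=C(C)C)C(=O)CC(=O)[C@@H](C2=O)C1(C)C | intermediate
15 | 7-exo-{2-[(tert-butyldiphenylsilyl)oxy]ethyl}-5-geranyl-4-methoxy-8,8-dimethylbicyclo[3.3.1]non-3-ene-2,9-dione (bridgeheads as in 14) | CC(C)(C)[Si](c1ccccc1)(c1ccccc1)OCC[C@H]1C[C@]2(C/C=C(\C)CCC=C(C)C)C(OC)=CC(=O)[C@@H](C2=O)C1(C)C | intermediate
16 | benzoyl chloride | O=C(Cl)c1ccccc1 | starting material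
17 | 1-benzoyl-7-exo-{2-[(tert-butyldiphenylsilyl)oxy]ethyl}-5-geranyl-4-methoxy-8,8-dimethylbicyclo[3.3.1]non-3-ene-2,9-dione | CC(C)(C)[Si](c1ccccc1)(c1ccccc1)OCC[C@H]1C[C@]2(C/C=C(\C)CCC=C(C)C)C(OC)=CC(=O)[C@@](C(=O)c3ccccc3)(C2=O)C1(C)C | intermediate
18 | 1-benzoyl-5-geranyl-7-exo-(2-hydroxyethyl)-4-methoxy-8,8-dimethylbicyclo[3.3.1]non-3-ene-2,9-dione | OCC[C@H]1C[C@]2(C/C=C(\C)CCC=C(C)C)C(OC)=CC(=O)[C@@](C(=O)c3ccccc3)(C2=O)C1(C)C | intermediate
19 | 1-benzoyl-5-geranyl-4-methoxy-8,8-dimethyl-7-exo-(2-oxoethyl)bicyclo[3.3.1]non-3-ene-2,9-dione (not isolated) | O=CC[C@H]1C[C@]2(C/C=C(\C)CCC=C(C)C)C(OC)=CC(=O)[C@@](C(=O)c3ccccc3)(C2=O)C1(C)C | intermediate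
20 | (E)-2-[1-benzoyl-5-geranyl-4-methoxy-8,8-dimethyl-2,9-dioxobicyclo[3.3.1]non-3-en-7-ylidene]acetaldehyde | O=C/C=C1\C[C@]2(C/C=C(\C)CCC=C(C)C)C(OC)=CC(=O)[C@@](C(=O)c3ccccc3)(C2=O)C1(C)C | intermediate
21 | 1-benzoyl-5-geranyl-4-methoxy-8,8-dimethyl-7-endo-(2-oxoethyl)bicyclo[3.3.1]non-3-ene-2,9-dione | O=CC[C@@H]1C[C@]2(C/C=C(\C)CCC=C(C)C)C(OC)=CC(=O)[C@@](C(=O)c3ccccc3)(C2=O)C1(C)C | intermediate
22 | 1-benzoyl-7-endo-(2,2-dimethoxyethyl)-5-geranyl-4-methoxy-8,8-dimethylbicyclo[3.3.1]non-3-ene-2,9-dione | COC(OC)C[C@@H]1C[C@]2(C/C=C(\C)CCC=C(C)C)C(OC)=CC(=O)[C@@](C(=O)c3ccccc3)(C2=O)C1(C)C | intermediate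
23 | 1-benzoyl-7-endo-(2,2-dimethoxyethyl)-5-geranyl-8,8-dimethylbicyclo[3.3.1]nonane-2,4,9-trione | COC(OC)C[C@@H]1C[C@]2(C/C=C(\C)CCC=C(C)C)C(=O)CC(=O)[C@@](C(=O)c3ccccc3)(C2=O)C1(C)C | intermediate
24 | isobutyraldehyde | CC(C)C=O | starting material
25 | 1-benzoyl-7-endo-(2,2-dimethoxyethyl)-5-geranyl-8,8-dimethyl-3-(2-methylpropylidene)bicyclo[3.3.1]nonane-2,4,9-trione (not isolated) | COC(OC)C[C@@H]1C[C@]2(C/C=C(\C)CCC=C(C)C)C(=O)C(=CC(C)C)C(=O)[C@@](C(=O)c3ccccc3)(C2=O)C1(C)C | intermediate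
26 | 1-benzoyl-7-endo-(2,2-dimethoxyethyl)-5-geranyl-4-hydroxy-8,8-dimethyl-3-(2-methylprop-1-en-1-yl)bicyclo[3.3.1]non-3-ene-2,9-dione | COC(OC)C[C@@H]1C[C@]2(C/C=C(\C)CCC=C(C)C)C(O)=C(C=C(C)C)C(=O)[C@@](C(=O)c3ccccc3)(C2=O)C1(C)C | intermediate
27 | isoprene | C=CC(C)=C | starting material
28 | benzenesulfonyl chloride | O=S(=O)(Cl)c1ccccc1 | starting material
29 | {[(2E)-4-chloro-2-methylbut-2-en-1-yl]sulfonyl}benzene | ClC/C=C(\C)CS(=O)(=O)c1ccccc1 | intermediate
30 | 1-benzoyl-7-endo-(2,2-dimethoxyethyl)-5-geranyl-8,8-dimethyl-3-endo-(2-methylprop-1-en-1-yl)-3-exo-[(2E)-3-methyl-4-(phenylsulfonyl)but-2-en-1-yl]bicyclo[3.3.1]nonane-2,4,9-trione | COC(OC)C[C@@H]1C[C@]2(C/C=C(\C)CCC=C(C)C)C(=O)[C@](C/C=C(\C)CS(=O)(=O)c3ccccc3)(C=C(C)C)C(=O)[C@@](C(=O)c3ccccc3)(C2=O)C1(C)C | intermediate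
31 | 1-benzoyl-5-geranyl-8,8-dimethyl-3-endo-(2-methylprop-1-en-1-yl)-3-exo-[(2E)-3-methyl-4-(phenylsulfonyl)but-2-en-1-yl]-7-endo-(2-oxoethyl)bicyclo[3.3.1]nonane-2,4,9-trione | O=CC[C@@H]1C[C@]2(C/C=C(\C)CCC=C(C)C)C(=O)[C@](C/C=C(\C)CS(=O)(=O)c3ccccc3)(C=C(C)C)C(=O)[C@@](C(=O)c3ccccc3)(C2=O)C1(C)C | intermediate
32 | 2-{1-benzoyl-5-geranyl-8,8-dimethyl-3-endo-(2-methylprop-1-en-1-yl)-3-exo-[(2E)-3-methyl-4-(phenylsulfonyl)but-2-en-1-yl]-2,4,9-trioxobicyclo[3.3.1]nonan-7-endo-yl}acetic acid | OC(=O)C[C@@H]1C[C@]2(C/C=C(\C)CCC=C(C)C)C(=O)[C@](C/C=C(\C)CS(=O)(=O)c3ccccc3)(C=C(C)C)C(=O)[C@@](C(=O)c3ccccc3)(C2=O)C1(C)C | intermediate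
33 | C7-endo methyl radical (Ce radical) from decarboxylation of 32 (not isolated) | [CH2][C@@H]1C[C@]2(C/C=C(\C)CCC=C(C)C)C(=O)[C@](C/C=C(\C)CS(=O)(=O)c3ccccc3)(C=C(C)C)C(=O)[C@@](C(=O)c3ccccc3)(C2=O)C1(C)C | intermediate
34 | tertiary Cc radical after 7-exo closure of the cage (not isolated) | O=S(=O)(c1ccccc1)C/C(C)=C/C[C@@]23C(=O)[C@@]4(C/C=C(\C)CCC=C(C)C)C[C@@H](C[C@H]2[C](C)C)C(C)(C)[C@](C(=O)c1ccccc1)(C4=O)C3=O | intermediate
35 | β-sulfonyl tertiary radical after 5-exo closure of the cyclopentane (not isolated) | C[C](CS(=O)(=O)c1ccccc1)[C@@H]1C[C@@]23C(=O)[C@@]4(C/C=C(\C)CCC=C(C)C)C[C@@H](C[C@H]2C1(C)C)C(C)(C)[C@](C(=O)c1ccccc1)(C4=O)C3=O | intermediate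
36 | target CNP0110731.1 | C=C(C)[C@@H]1C[C@@]23C(=O)[C@@]4(C/C=C(\C)CCC=C(C)C)C[C@@H](C[C@H]2C1(C)C)C(C)(C)[C@](C(=O)c1ccccc1)(C4=O)C3=O | target

**Step count and risks**

Total steps: 22. Longest linear sequence: 21 steps (steps 1–17 and 19–22); step 18 makes the side arm.

Steps most likely to fail:

1. Step 22 (Proposed new method). Radical 33 may couple with a second radical at the anode surface or be oxidised further to the cation before the 7-exo addition takes place, and alkoxide formed at the cathode may cleave the triacylmethane at C1. Fallback with known chemistry (reductive radical generation from a redox-active ester and trapping by an allyl sulfone): acid 32 is esterified with N-hydroxyphthalimide (DIC, DMAP cat., CH2Cl2) to the N-(acyloxy)phthalimide F1, which is irradiated with blue light in the presence of Ru(bpy)3(PF6)2 (1 mol %) and Hantzsch ester in CH2Cl2 at rt. The same Ce radical then forms at a low stationary concentration and away from an electrode, and the route is rejoined at target 36.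

2. Step 11. Lithiation may occur at the vinylic C3 instead of the bridgehead, and acylation at C1 next to the C8 gem-dimethyl group may be too slow. Fallback: starting from 15, C3 is blocked and the bridgehead is iodinated (LDA, TMSCl, then LDA, I2, THF, −78 °C) to give the 3-trimethylsilyl bridgehead iodide F2. Iodine–magnesium exchange (i-PrMgCl·LiCl, THF, −78 °C) and addition to benzaldehyde give the bridgehead carbinol F3, and DMP oxidation gives the 3-trimethylsilyl benzoyl compound F4. Treatment with HF·pyridine under the conditions of step 12 removes both silyl groups and rejoins the route at 18.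

3. Step 17. The alkylidene trione 25 may be intercepted by a second molecule of trione (Michael addition), or the enol of 26 may add to its own isobutenyl group under the acidic co-catalyst. Fallback: starting from 22, α-iodination of the vinylogous ester (I2, pyridine, CH2Cl2) gives the 3-iodo compound F5. Stille coupling with tributyl(2-methylprop-1-en-1-yl)stannane (Pd(PPh3)4, CuI, DMF, 50 °C) gives the 3-isobutenyl vinylogous ester F6, and demethylation under the conditions of step 16 rejoins the route at 26.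

**Further compounds**

F1 | step 22 | N-(acyloxy)phthalimide of acid 32 | O=C(C[C@@H]1C[C@]2(C/C=C(\C)CCC=C(C)C)C(=O)[C@](C/C=C(\C)CS(=O)(=O)c3ccccc3)(C=C(C)C)C(=O)[C@@](C(=O)c3ccccc3)(C2=O)C1(C)C)ON1C(=O)c2ccccc2C1=O
F2 | step 11 | 7-exo-{2-[(tert-butyldiphenylsilyl)oxy]ethyl}-5-geranyl-1-iodo-4-methoxy-8,8-dimethyl-3-(trimethylsilyl)bicyclo[3.3.1]non-3-ene-2,9-dione | CC(C)(C)[Si](c1ccccc1)(c1ccccc1)OCC[C@H]1C[C@]2(C/C=C(\C)CCC=C(C)C)C(OC)=C([Si](C)(C)C)C(=O)[C@@](I)(C2=O)C1(C)C
F3 | step 11 | 7-exo-{2-[(tert-butyldiphenylsilyl)oxy]ethyl}-5-geranyl-1-[hydroxy(phenyl)methyl]-4-methoxy-8,8-dimethyl-3-(trimethylsilyl)bicyclo[3.3.1]non-3-ene-2,9-dione (carbinol epimers) | CC(C)(C)[Si](c1ccccc1)(c1ccccc1)OCC[C@H]1C[C@]2(C/C=C(\C)CCC=C(C)C)C(OC)=C([Si](C)(C)C)C(=O)[C@@](C(O)c3ccccc3)(C2=O)C1(C)C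
F4 | step 11 | 1-benzoyl-7-exo-{2-[(tert-butyldiphenylsilyl)oxy]ethyl}-5-geranyl-4-methoxy-8,8-dimethyl-3-(trimethylsilyl)bicyclo[3.3.1]non-3-ene-2,9-dione | CC(C)(C)[Si](c1ccccc1)(c1ccccc1)OCC[C@H]1C[C@]2(C/C=C(\C)CCC=C(C)C)C(OC)=C([Si](C)(C)C)C(=O)[C@@](C(=O)c3ccccc3)(C2=O)C1(C)C
F5 | step 17 | 1-benzoyl-7-endo-(2,2-dimethoxyethyl)-5-geranyl-3-iodo-4-methoxy-8,8-dimethylbicyclo[3.3.1]non-3-ene-2,9-dione | COC(OC)C[C@@H]1C[C@]2(C/C=C(\C)CCC=C(C)C)C(OC)=C(I)C(=O)[C@@](C(=O)c3ccccc3)(C2=O)C1(C)C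
F6 | step 17 | 1-benzoyl-7-endo-(2,2-dimethoxyethyl)-5-geranyl-4-methoxy-8,8-dimethyl-3-(2-methylprop-1-en-1-yl)bicyclo[3.3.1]non-3-ene-2,9-dione | COC(OC)C[C@@H]1C[C@]2(C/C=C(\C)CCC=C(C)C)C(OC)=C(C=C(C)C)C(=O)[C@@](C(=O)c3ccccc3)(C2=O)C1(C)C
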